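**Plan**

- Retrosynthesis: both ester C–O bonds are cut (twofold Mitsunobu esterification with inversion at C6) to give an α-truxillic diacid, the solid-state [2+2] dimer of O-acetylferulic acid, and two molecules of 6-epi-incarvilline. In the alkaloid the cyclopentane bonds C5–C4a and C7–C7a are cut together, then C4–CH3 and C7–CH3.
- Forward: the piperidine ring is bought as an N-Boc enone, and the cyclopentane ring is annulated onto its C4a=C7a alkene in one amine-catalysed Michael/alkylation event. The C4 carbonyl then becomes C=CH2 and CH–CH3, C7 is methylated and decarboxylated, C6 is reduced, N-Boc becomes N-CH3, and the halves are joined and deacetylated.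
- Enabling feature: in the cyclopenta[c]pyridine unit the oxygenated C6 lies between C5 and C7 of the five-membered ring, so C5–C6–C7 is an acetoacetate-type 1,3-ambiphile (C7 nucleophilic, C5 electrophilic as CH2Br). The ring-fusion atoms C4a/C7a are an enone alkene as long as the methyl-bearing C4 of the piperidine ring is held as a ketone; that ketone and the C7 ester are the helpers and are removed later.
- Stereochemistry: C7a is set by a chiral primary amine catalyst and C4a is relayed in the same event (cis closure). C4 comes from hydrogenation on the face away from the cyclopentane, C7 from equilibration, C6 from convex-face hydride followed by Mitsunobu inversion, and the cyclobutane from crystal packing.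

Key step: step 2

Assumption (chemistry): the 9-amino(9-deoxy)epi-cinchona amine is used as the pseudoenantiomer that leads to the (7aR) adduct, and crystalline O-acetylferulic acid is taken to pack head-to-tail.

**Route**

Step 1
Reactants: 1 benzyl 3-oxobutanoate
Product: 2 benzyl 4-bromo-3-oxobutanoate
Conditions: Br2 (1.0 equiv), Et2O, 0 °C to rt, 16 h
Reagents that add atoms: bromine, BrBr
Why: Electrophilic α-bromination of the enol; the first-formed 2-bromo ester should isomerise under the HBr released to the more stable terminal 4-bromo keto ester, as is usual for acetoacetates, and no stereocenter is formed.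

Step 2
Reactants: 3 tert-butyl 3-oxo-3,6-dihydropyridine-1(2H)-carboxylate; 2 benzyl 4-bromo-3-oxobutanoate
Product: 5 7-benzyl 2-tert-butyl (4aR,7S,7aR)-4,6-dioxooctahydro-2H-cyclopenta[c]pyridine-2,7-dicarboxylate, via Michael adduct 4 (not isolated)
Conditions: 9-amino(9-deoxy)epi-quinine or 9-amino(9-deoxy)epi-quinidine (20 mol%, whichever pseudoenantiomer delivers 7aR), CF3CO2H (40 mol%), NaHCO3 (1.2 equiv, solid), toluene, 0 °C to rt
Reagents that add atoms: none
Why: Proposed new method: the primary amine condenses with the ketone of 3 (future C4) to an iminium ion, the C2 carbon of keto ester 2 adds in Michael fashion to C7a, and the resulting C4=C4a enamine (as in 4) displaces bromide from the tethered CH2Br before hydrolysis returns the catalyst, so that C7–C7a and C5–C4a form in one catalytic cycle; the closest known reactions are the secondary-amine-catalysed domino Michael/α-alkylation of enals with 4-bromoacetoacetates to cyclopentanones and the primary-amine-catalysed Michael/alkylation cyclopropanation of cyclic enones with bromomalonates. The cyclopentane ring closes by 5-exo-tet C-alkylation of the enamine carbon at an sp3 carbon activated by the adjacent ketone. C7a is set by the catalyst, whose protonated quinuclidine and quinoline shield one face of the iminium ion; C4a follows by substrate control, because the bromomethyl ketone hangs from C7a and can reach the planar enamine carbon only from its own face, which enforces the cis fusion; C7 lies between two carbonyls and is labile. The step needs conjugate over direct addition, C- over O-attack of the keto ester, and enamine C-alkylation over N-alkylation of the catalyst; the soft iminium acceptor, the intramolecular five-ring closure and the twofold protonation of the catalyst should secure these, while solid NaHCO3 takes up HBr.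

Step 3
Reactants: 5 7-benzyl 2-tert-butyl (4aR,7S,7aR)-4,6-dioxooctahydro-2H-cyclopenta[c]pyridine-2,7-dicarboxylate
Product: 6 7-benzyl 2-tert-butyl (4aR,7S,7aR)-4-methylidene-6-oxooctahydro-2H-cyclopenta[c]pyridine-2,7-dicarboxylate
Conditions: Ph3PCH3Br (2.6 equiv), KOtBu (2.5 equiv), THF, 0 °C; then 5, −20 to 0 °C
Reagents that add atoms: methyltriphenylphosphonium bromide, C[P+](c1ccccc1)(c1ccccc1)c1ccccc1.[Br-]
Why: Wittig methylenation in which the first equivalent of ylide turns the β-keto ester into its enolate and so masks the C6 ketone, leaving only the C4 piperidinone carbonyl to react; no new stereocenter is formed and the low temperature should keep C4a from epimerising.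

Step 4
Reactants: 6 7-benzyl 2-tert-butyl (4aR,7S,7aR)-4-methylidene-6-oxooctahydro-2H-cyclopenta[c]pyridine-2,7-dicarboxylate
Product: 7 7-benzyl 2-tert-butyl (4aR,7R,7aR)-7-methyl-4-methylidene-6-oxooctahydro-2H-cyclopenta[c]pyridine-2,7-dicarboxylate
Conditions: MeI (1.5 equiv), K2CO3 (2 equiv), acetone, rt
Reagents that add atoms: iodomethane, CI
Why: C-alkylation of the β-keto ester enolate, with methyl expected to enter on the face away from the C1 methylene on C7a; the configuration of this quaternary center does not matter because it is reset after decarboxylation.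

Step 5
Reactants: 7 7-benzyl 2-tert-butyl (4aR,7R,7aR)-7-methyl-4-methylidene-6-oxooctahydro-2H-cyclopenta[c]pyridine-2,7-dicarboxylate
Product: 9 tert-butyl (4R,4aS,7S,7aR)-4,7-dimethyl-6-oxooctahydro-2H-cyclopenta[c]pyridine-2-carboxylate, via keto acid 8 (not isolated)
Conditions: H2 (1 atm), palladium on carbon (Pd/C, 10 wt%), EtOAc, rt; filter; toluene, 80 °C; then DBU (0.2 equiv), rt
Reagents that add atoms: none
Why: Hydrogenolysis of the benzyl ester and syn hydrogenation of the exocyclic alkene, then decarboxylation of the β-keto acid: allylic 1,3-strain should hold the C5–C4a bond pseudoaxial so that hydrogen reaches C4 from the opposite face (4-methyl cis to the cyclopentane, equatorial), and DBU should equilibrate C7 to the more stable methyl trans to the C1 methylene.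

Step 6
Reactants: 9 tert-butyl (4R,4aS,7S,7aR)-4,7-dimethyl-6-oxooctahydro-2H-cyclopenta[c]pyridine-2-carboxylate
Product: 11 6-epi-incarvilline, (4R,4aS,6S,7S,7aR)-2,4,7-trimethyloctahydro-1H-cyclopenta[c]pyridin-6-ol, via carbamate alcohol 10 (not isolated)
Conditions: LiAlH4 (5 equiv), THF, −78 to 0 °C, then reflux; aqueous NaOH work-up
Reagents that add atoms: none
Why: Hydride reduction of the ketone at low temperature, then of the Boc carbamate to N-methyl at reflux; a small hydride should attack C6 from the convex face (the usual trans preference of 2-methylcyclopentanones), giving the endo 6S alcohol trans to the 7-methyl.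

Step 7
Reactants: 12 (E)-4-acetoxy-3-methoxycinnamic acid (two molecules)
Product: 13 (1α,2α,3β,4β)-2,4-bis(4-acetoxy-3-methoxyphenyl)cyclobutane-1,3-dicarboxylic acid
Conditions: crystalline powder, hν (medium-pressure Hg lamp, Pyrex filter), rt, solid turned over periodically
Reagents that add atoms: none
Why: Topochemical [2+2] photodimerisation in which inversion-related, head-to-tail stacked molecules should give the centrosymmetric α-truxillic dimer; the E geometry keeps aryl and carboxyl trans on each former alkene and the packing sets the 1,3-trans relationships.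

Step 8
Reactants: 11 6-epi-incarvilline (2.2 equiv); 13 (1α,2α,3β,4β)-2,4-bis(4-acetoxy-3-methoxyphenyl)cyclobutane-1,3-dicarboxylic acid
Product: 14 4,4′-di-O-acetylincarvillateine
Conditions: PPh3 (3 equiv), DIAD (3 equiv), THF, 0 °C to rt
Reagents that add atoms: none
Why: Twofold Mitsunobu esterification in which each carboxylate displaces the activated endo hydroxyl by SN2 with inversion (6S to 6R), placing the ester oxygen cis to the 7-methyl; the phenols are masked as acetates and the tertiary amines are tolerated.

Step 9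
Reactants: 14 4,4′-di-O-acetylincarvillateine
Product: 15 incarvillateine (CNP0283097.2)
Conditions: pyrrolidine (4 equiv), CH2Cl2, 0 °C to rt
Reagents that add atoms: none
Why: Chemoselective aminolysis of the two aryl acetates, which should be far faster than attack on the hindered secondary cyclobutane esters; no stereocenter is touched.

**Compound list**

1 | benzyl 3-oxobutanoate | CC(=O)CC(=O)OCc1ccccc1 | starting material
2 | benzyl 4-bromo-3-oxobutanoate | BrCC(=O)CC(=O)OCc1ccccc1 | intermediate
3 | tert-butyl 3-oxo-3,6-dihydropyridine-1(2H)-carboxylate | O=C1C=CCN(C(=O)OC(C)(C)C)C1 | starting material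
4 | tert-butyl (3R)-3-[1-(benzyloxy)-4-bromo-1,3-dioxobutan-2-yl]-5-oxopiperidine-1-carboxylate (Michael adduct, held as its enamine with the catalyst) | O=C1C[C@@H](CN(C(=O)OC(C)(C)C)C1)C(C(=O)OCc1ccccc1)C(=O)CBr | intermediate
5 | 7-benzyl 2-tert-butyl (4aR,7S,7aR)-4,6-dioxooctahydro-2H-cyclopenta[c]pyridine-2,7-dicarboxylate (cis-fused; C7 labile) | O=C1C[C@@H]2[C@@H](CN(C(=O)OC(C)(C)C)CC2=O)[C@@H]1C(=O)OCc1ccccc1 | intermediate
6 | 7-benzyl 2-tert-butyl (4aR,7S,7aR)-4-methylidene-6-oxooctahydro-2H-cyclopenta[c]pyridine-2,7-dicarboxylate | O=C1C[C@@H]2[C@@H](CN(C(=O)OC(C)(C)C)CC2=C)[C@@H]1C(=O)OCc1ccccc1 | intermediate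
7 | 7-benzyl 2-tert-butyl (4aR,7R,7aR)-7-methyl-4-methylidene-6-oxooctahydro-2H-cyclopenta[c]pyridine-2,7-dicarboxylate | O=C1C[C@@H]2[C@@H](CN(C(=O)OC(C)(C)C)CC2=C)[C@@]1(C)C(=O)OCc1ccccc1 | intermediate
8 | (4R,4aS,7R,7aR)-2-(tert-butoxycarbonyl)-4,7-dimethyl-6-oxooctahydro-1H-cyclopenta[c]pyridine-7-carboxylic acid | O=C1C[C@@H]2[C@@H](CN(C(=O)OC(C)(C)C)C[C@@H]2C)[C@@]1(C)C(=O)O | intermediate
9 | tert-butyl (4R,4aS,7S,7aR)-4,7-dimethyl-6-oxooctahydro-2H-cyclopenta[c]pyridine-2-carboxylate | O=C1C[C@@H]2[C@@H](CN(C(=O)OC(C)(C)C)C[C@@H]2C)[C@@H]1C | intermediate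
10 | tert-butyl (4R,4aS,6S,7S,7aR)-6-hydroxy-4,7-dimethyloctahydro-2H-cyclopenta[c]pyridine-2-carboxylate (as its aluminium alkoxide) | O[C@H]1C[C@@H]2[C@@H](CN(C(=O)OC(C)(C)C)C[C@@H]2C)[C@@H]1C | intermediate
11 | 6-epi-incarvilline, (4R,4aS,6S,7S,7aR)-2,4,7-trimethyloctahydro-1H-cyclopenta[c]pyridin-6-ol | O[C@H]1C[C@@H]2[C@@H](CN(C)C[C@@H]2C)[C@@H]1C | intermediate
12 | (E)-4-acetoxy-3-methoxycinnamic acid (O-acetylferulic acid) | COc1cc(/C=C/C(=O)O)ccc1OC(C)=O | starting material
13 | (1α,2α,3β,4β)-2,4-bis(4-acetoxy-3-methoxyphenyl)cyclobutane-1,3-dicarboxylic acid (centrosymmetric, achiral) | COc1cc([C@H]2[C@H](C(=O)O)[C@H](c3ccc(OC(C)=O)c(OC)c3)[C@H]2C(=O)O)ccc1OC(C)=O | intermediate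
14 | 4,4′-di-O-acetylincarvillateine (bis[(4R,4aS,6R,7S,7aR)-2,4,7-trimethyloctahydro-1H-cyclopenta[c]pyridin-6-yl] ester of 13) | COc1cc([C@H]2[C@H](C(=O)O[C@@H]3C[C@@H]4[C@@H](CN(C)C[C@@H]4C)[C@@H]3C)[C@H](c3ccc(OC(C)=O)c(OC)c3)[C@H]2C(=O)O[C@@H]2C[C@@H]3[C@@H](CN(C)C[C@@H]3C)[C@@H]2C)ccc1OC(C)=O | intermediate
15 | incarvillateine (CNP0283097.2) | COc1cc([C@H]2[C@H](C(=O)O[C@@H]3C[C@@H]4[C@@H](CN(C)C[C@@H]4C)[C@@H]3C)[C@H](c3ccc(O)c(OC)c3)[C@H]2C(=O)O[C@@H]2C[C@@H]3[C@@H](CN(C)C[C@@H]3C)[C@@H]2C)ccc1O | target

**Count**

Total steps: 9. Longest linear sequence: 8 steps (steps 1, 2, 3, 4, 5, 6, 8, 9); step 7 is a one-step branch.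

**Steps most likely to fail, with fallbacks**

1. Step 2 (Proposed new method). The iminium face may be poorly discriminated, the keto ester may react through oxygen, or the bromo ketone may alkylate the catalyst nitrogen instead of the enamine carbon.
 Fallback (known chemistry, from 3, returning at 9): a zerovalent-palladium trimethylenemethane [3+2] cycloaddition (Pd(OAc)2, P(OiPr)3, THF, reflux) of 3 with 3-acetoxy-2-(trimethylsilylmethyl)but-1-ene should give the cis-fused methylene ketone F1. The methyl-bearing donor carbon bonds to the β-carbon C7a, and either C7 epimer serves. F1 forms as the racemate and is resolved by preparative chromatography on a chiral stationary phase. MeMgBr/CeCl3 then adds to the C4 ketone from the face away from the cyclopentane to give the carbinol F2, and ozonolysis (O3, then Me2S) unmasks the C6 ketone in the keto carbinol F3. Burgess dehydration is a syn elimination and cannot remove the ring-fusion hydrogen, which is trans to the hydroxyl, so it should give the exocyclic alkene F4 together with the endocyclic enecarbamate F5. Hydrogenation of both (H2, Pd/C) on the face away from the cyclopentane, then DBU equilibration at C7, leads to 9.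

2. Step 3. The ring-fusion center C4a may epimerise under the basic ylide, or the β-keto ester carbonyl may be attacked if enolate masking is incomplete.
 Fallback (from 5, returning at 7): the order is reversed and the masking tactic is replaced by steric differentiation. C-methylation of 5 (MeI, K2CO3, acetone) gives the quaternary diketo ester F6, whose C6 ketone is now neopentylic. A non-basic Takai–Lombardo methylenation (Zn, CH2Br2, TiCl4, THF/CH2Cl2) of the unhindered piperidinone carbonyl then gives 7.

3. Step 8. The twofold SN2 displacement at a hindered secondary carbinol may stall after one esterification or divert to elimination.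
 Fallback (from 11 and 13, returning at 14): one Mitsunobu inversion of 11 with the small, acidic 4-nitrobenzoic acid (PPh3, DIAD) gives the 4-nitrobenzoate F7. Methanolysis (K2CO3, MeOH) gives incarvilline F8 with the exo hydroxyl. This is acylated with retention by the diacid dichloride F9 (from 13 with oxalyl chloride and catalytic DMF) in CH2Cl2 with Et3N and DMAP to give 14.

**Further compounds**

F1 | step 2 | tert-butyl (4aR,7S,7aS)-7-methyl-6-methylidene-4-oxooctahydro-2H-cyclopenta[c]pyridine-2-carboxylate (formed as racemate, resolved) | C=C1C[C@@H]2[C@@H](CN(C(=O)OC(C)(C)C)CC2=O)[C@@H]1C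
F2 | step 2 | tert-butyl (4R,4aR,7S,7aS)-4-hydroxy-4,7-dimethyl-6-methylideneoctahydro-2H-cyclopenta[c]pyridine-2-carboxylate | C=C1C[C@@H]2[C@@H](CN(C(=O)OC(C)(C)C)C[C@]2(C)O)[C@@H]1C
F3 | step 2 | tert-butyl (4R,4aR,7S,7aR)-4-hydroxy-4,7-dimethyl-6-oxooctahydro-2H-cyclopenta[c]pyridine-2-carboxylate | O=C1C[C@@H]2[C@@H](CN(C(=O)OC(C)(C)C)C[C@]2(C)O)[C@@H]1C
F4 | step 2 | tert-butyl (4aR,7S,7aR)-7-methyl-4-methylidene-6-oxooctahydro-2H-cyclopenta[c]pyridine-2-carboxylate | O=C1C[C@@H]2[C@@H](CN(C(=O)OC(C)(C)C)CC2=C)[C@@H]1C
F5 | step 2 | tert-butyl (4aR,7S,7aR)-4,7-dimethyl-6-oxo-1,4a,5,6,7,7a-hexahydro-2H-cyclopenta[c]pyridine-2-carboxylate | O=C1C[C@@H]2[C@@H](CN(C(=O)OC(C)(C)C)C=C2C)[C@@H]1C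
F6 | step 3 | 7-benzyl 2-tert-butyl (4aR,7R,7aR)-7-methyl-4,6-dioxooctahydro-2H-cyclopenta[c]pyridine-2,7-dicarboxylate | O=C1C[C@@H]2[C@@H](CN(C(=O)OC(C)(C)C)CC2=O)[C@@]1(C)C(=O)OCc1ccccc1
F7 | step 8 | (4R,4aS,6R,7S,7aR)-2,4,7-trimethyloctahydro-1H-cyclopenta[c]pyridin-6-yl 4-nitrobenzoate | O=C(O[C@@H]1C[C@@H]2[C@@H](CN(C)C[C@@H]2C)[C@@H]1C)c1ccc(cc1)[N+](=O)[O-]
F8 | step 8 | incarvilline, (4R,4aS,6R,7S,7aR)-2,4,7-trimethyloctahydro-1H-cyclopenta[c]pyridin-6-ol | O[C@@H]1C[C@@H]2[C@@H](CN(C)C[C@@H]2C)[C@@H]1C
F9 | step 8 | (1α,2α,3β,4β)-2,4-bis(4-acetoxy-3-methoxyphenyl)cyclobutane-1,3-dicarbonyl dichloride | COc1cc([C@H]2[C@H](C(=O)Cl)[C@H](c3ccc(OC(C)=O)c(OC)c3)[C@H]2C(=O)Cl)ccc1OC(C)=O
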